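**No constants.** I had no rate constants for this flask, just two earlier runs, so I looked for a scale whose zero needs none.

| flask | free monomer | pre-initiator | remark | time |
|---|---|---|---|---|
| dusk | 1 M | 48 mM | run made earlier |  |
| midnight | 2 M | 96 mM | run made earlier |  |
| flask | 2.0 M | 48 mM |  | 3.0 min |

| run | time / s | monomer in chains / % | free monomer / % |
|---|---|---|---|
| dusk | 10.0 | 1.1 | 100.1 |
| dusk | 15.0 | 0.9 | 98.5 |
| dusk | 30.0 | 5.8 | 94.0 |
| dusk | 60.0 | 26.2 | 74.1 |
| dusk | 120 | 59.1 | 41.9 |
| midnight | 20.0 | 8.6 | 91.0 |
| midnight | 40.0 | 31.4 | 68.2 |
| midnight | 60.0 | 56.2 | 43.2 |
| midnight | 80.0 | 72.1 | 28.2 |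
| midnight | 120 | 84.1 | 16.2 |

(readings scatter by 0.5 percentage points)

1. average number of monomer units in a chain (chains begun, living or dead) at 3.0 min
2. part of the free monomer that has reacted at 3.0 min

- the average divides the monomer in chains by the number of chains begun, living and dead together
- the earlier runs do not show the number of chains; that part of a forecast is a guess

**Statistical zero.** Suppose each pre-initiator began one chain and the charged free monomer went wholly into chains. A chain would then hold S = 41.7 units, the charge ratio, which I call the statistical length. Really dp = S·c/f, where c is the part reacted and f the share of pre-initiator that has begun chains.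

**What matters.** S comes from the charges and carries no reading error. dp moves in proportion to c, which the runs can give. It moves inversely with f, which they do not show, so f is the weak number.

**My numbers.** Midnight's monomer in chains grew faster in its second interval (23 percentage points) than in its first (8.6 %), so chains were still beginning, and I guessed f = 0.7. The flask has midnight's free monomer and half its pre-initiator. If chains begin at a steady pace, uptake follows pre-initiator times time squared, which puts the flask at 127 s on midnight's clock. That lies near midnight's last reading, so I took c = 83.8 % and dp = 49.9.

**The result.** The forecast gave 71 % for c and, on the ground “Activation should be nearly complete by 180 s”, 32 for dp. The flask gave 51.8 and 84.5 %.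

    free monomer + initiator → living end + monomer in chains (k = 0.0806 /M/s)
    free monomer + living end → monomer in chains + living end, rate k2*[living end]*[free monomer] (k = 0.917 /M/s)
    monomer in chains + living end → free monomer + living end, rate k3*[living end] as long as [monomer in chains] is above zero (k = 0.239 /s)
    pre-initiator ⇌ initiator (K = 0.295, k = 0.0118 /s)

**Neighbour flask.** At 3.00 min the flask held 0.0327 M of living end, so f was 68.0 %. The neighbour with 12.0 mM of pre-initiator has S = 167, and its clock reads 63.6 s, beside midnight's 60.0 s reading of 56.8 % reacted. It gave c = 53.7 %. Its 0.00927 M of living end makes f = 77.3 %, and S·c/f comes to 116, with its dp at 116.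

(All runs were computed with constants of no real substance; the scatter is artificial.)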